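**Retrosynthetic overview**

1. The target is epioritin-(4β→6)-epioritin-4α-ol. In both A rings the C8 hydroxyl lies between the pyran oxygen O1 (on C8a) and the C7 oxygen. Without these two oxygens each A ring is a 7-oxygenated, resorcinol-type ring that alkylates well at C6, and C8–H, flanked by O1 and a C7 O-carbamate, is the aryl proton an alkyllithium removes first.
2. Last skeletal bonds: both C8–O bonds, made together by carbamate-directed ortho-lithiation, borylation and oxidation of the protected 8,8′-dideoxy dimer. Then LiAlH4 removes the carbamates and fluoride removes all silyl ethers. The lower 3,4-diol is carried as a bis-TBS ether, so no acid step is needed.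
3. C4(upper)–C6(lower) bond: silver-promoted Friedel–Crafts reaction of a 4β-benzylsulfanyl donor with an all-cis 3,4-bis(silyloxy) acceptor. Both come from one 7-O-benzyl-4′-O-TIPS-epiguibourtinidol monomer (C4 oxygen by DDQ, 4α-OH by oxidation and hydride reduction).
4. Monomer: O1–C2 bond by Mitsunobu etherification (inversion) of an erythro epoxy alcohol from a Sharpless kinetic resolution with 5-(benzyloxy)-2-bromophenol. Ring C is then closed through the C4–C4a bond by aryllithium opening of the epoxide.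
5. Ring order: rings A and B are bought. Ring C of the monomer is the only ring formed (once, used for both units). No ring is formed afterwards.

Key step: step 15

Remarks on the chemistry: 5-(benzyloxy)-2-bromophenol is taken as a purchasable building block. α and β refer to the usual flavan drawing (ring A left, O1 up); in these 2R compounds the C2 aryl group is α. The kinetic resolution of step 3 is assumed to give the epoxy alcohol in high enantiomeric purity; a residual minor enantiomer would end as a separable diastereomer after step 12.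

**Route**

Step 1
Reactants: 1 4-hydroxybenzaldehyde
Product: 2 4-[tri(propan-2-yl)silyloxy]benzaldehyde
Conditions: TIPSCl, imidazole, DMF, rt
Reagents that add atoms: chlorotri(propan-2-yl)silane (TIPSCl), CC(C)[Si](Cl)(C(C)C)C(C)C
Why: Silylation of the phenol (substitution at silicon with imidazole as base) installs a bulky ether that should survive the Grignard, organolithium, DDQ and hydride steps and does not direct lithiation later.

Step 2
Reactants: 2 4-[tri(propan-2-yl)silyloxy]benzaldehyde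
Product: 3 rac-1-{4-[tri(propan-2-yl)silyloxy]phenyl}prop-2-en-1-ol
Conditions: CH2=CHMgBr, THF, −78 to 0 °C; aq. NH4Cl
Reagents that add atoms: vinylmagnesium bromide, C=C[Mg]Br
Why: Grignard 1,2-addition to the aldehyde gives the secondary allylic alcohol that the kinetic resolution needs; the carbinol centre is formed racemic on purpose.

Step 3
Reactants: 3 rac-1-{4-[tri(propan-2-yl)silyloxy]phenyl}prop-2-en-1-ol
Product: 4 (S)-[(2R)-oxiran-2-yl]{4-[tri(propan-2-yl)silyloxy]phenyl}methanol (erythro epoxy alcohol)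
Conditions: Ti(OiPr)4 (0.2 equiv), L-(+)-diisopropyl tartrate (0.24 equiv), t-BuOOH (0.45 equiv), 4 Å MS, CH2Cl2, −20 °C
Reagents that add atoms: tert-butyl hydroperoxide, CC(C)(C)OO
Why: Sharpless asymmetric epoxidation run as a kinetic resolution: with L-(+)-DIPT the (R)-alcohol is epoxidised far faster than its antipode and only to the erythro epoxy alcohol, so the titanium tartrate catalyst sets the epoxide carbon (future C3, R) and selects the carbinol configuration, and unreacted (S)-3 is separated after less than half conversion.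

Step 4
Reactants: 4 (S)-[(2R)-oxiran-2-yl]{4-[tri(propan-2-yl)silyloxy]phenyl}methanol; 5 5-(benzyloxy)-2-bromophenol
Product: 6 (2R)-2-[(R)-[5-(benzyloxy)-2-bromophenoxy]{4-[tri(propan-2-yl)silyloxy]phenyl}methyl]oxirane (threo aryl ether)
Conditions: PPh3, DIAD, toluene, 0 °C to rt
Reagents that add atoms: none
Why: Mitsunobu etherification, in which the acidic bromophenol displaces the phosphonium-activated benzylic oxygen with inversion, sets the future C2 (R) and turns the erythro array into the threo array of a 2,3-cis flavan while the epoxide stays untouched.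

Step 5
Reactants: 6 (2R)-2-[(R)-[5-(benzyloxy)-2-bromophenoxy]{4-[tri(propan-2-yl)silyloxy]phenyl}methyl]oxirane
Product: 8 (2R,3R)-7-(benzyloxy)-2-{4-[tri(propan-2-yl)silyloxy]phenyl}chroman-3-ol (2,3-cis; protected epiguibourtinidol), via aryllithium 7 (not isolated)
Conditions: n-BuLi (1.1 equiv), THF, −78 °C, then to −20 °C; aq. NH4Cl
Reagents that add atoms: n-butyllithium, [Li]CCCC (lithium of intermediate 7 only; no atom other than hydrogen is added to 8)
Why: Parham-type cyclisation, a known way to flavan-3-ols from such aryl ethers: bromine–lithium exchange gives aryllithium 7, which opens the epoxide at its unhindered terminal carbon (6-endo) and so closes ring C through the C4–C4a bond without touching either stereocentre.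

Step 6
Reactants: 8 (2R,3R)-7-(benzyloxy)-2-{4-[tri(propan-2-yl)silyloxy]phenyl}chroman-3-ol
Product: 9 (2R,3R)-7-(benzyloxy)-3-[tert-butyl(dimethyl)silyloxy]-2-{4-[tri(propan-2-yl)silyloxy]phenyl}chromane
Conditions: TBSOTf, 2,6-lutidine, CH2Cl2, 0 °C
Reagents that add atoms: tert-butyldimethylsilyl triflate (TBSOTf), CC(C)(C)[Si](C)(C)OS(=O)(=O)C(F)(F)F
Why: Silylation with the silyl triflate and a hindered base caps the axial 3-hydroxyl, which the DDQ oxidation needs and which later keeps the lithiation substrate free of OH groups.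

Step 7
Reactants: 9 (2R,3R)-7-(benzyloxy)-3-[tert-butyl(dimethyl)silyloxy]-2-{4-[tri(propan-2-yl)silyloxy]phenyl}chromane
Product: 10 (2R,3R,4S)-7-(benzyloxy)-3-[tert-butyl(dimethyl)silyloxy]-2-{4-[tri(propan-2-yl)silyloxy]phenyl}chroman-4-ol (2,3-cis-3,4-trans; 4β-OH)
Conditions: DDQ (1.5 equiv), CH2Cl2/H2O (10:1), rt
Reagents that add atoms: water, O
Why: DDQ benzylic oxidation: hydride abstraction from C4, para to the benzyloxy group and ortho to O1, gives a quinone-methide-type cation that water captures on the β face, anti to the axial 3-silyloxy group, so the 4β-alcohol should form.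

Step 8
Reactants: 10 (2R,3R,4S)-7-(benzyloxy)-3-[tert-butyl(dimethyl)silyloxy]-2-{4-[tri(propan-2-yl)silyloxy]phenyl}chroman-4-ol
Product: 11 (2R,3S,4S)-7-(benzyloxy)-4-(benzylsulfanyl)-3-[tert-butyl(dimethyl)silyloxy]-2-{4-[tri(propan-2-yl)silyloxy]phenyl}chromane (4β-SBn; donor)
Conditions: BnSH (3 equiv), ZnI2 (0.2 equiv), 4 Å MS, CH2Cl2, 0 °C to rt
Reagents that add atoms: benzyl mercaptan, SCc1ccccc1
Why: Lewis-acid-catalysed thiolysis of the flavan-4-ol (SN1 through the same C4 cation) gives the thioether by attack anti to the 3-silyloxy group (4β) and provides a leaving group that only a thiophilic promoter activates.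

Step 9
Reactants: 10 (2R,3R,4S)-7-(benzyloxy)-3-[tert-butyl(dimethyl)silyloxy]-2-{4-[tri(propan-2-yl)silyloxy]phenyl}chroman-4-ol
Product: 12 (2R,3S)-7-(benzyloxy)-3-[tert-butyl(dimethyl)silyloxy]-2-{4-[tri(propan-2-yl)silyloxy]phenyl}chroman-4-one (2,3-cis)
Conditions: Dess–Martin periodinane, NaHCO3, CH2Cl2, 0 °C to rt
Reagents that add atoms: none
Why: Dess–Martin oxidation of the benzylic alcohol under buffered, non-basic conditions gives the 2,3-cis flavanone without enolisation at C3 or ring opening at C2.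

Step 10
Reactants: 12 (2R,3S)-7-(benzyloxy)-3-[tert-butyl(dimethyl)silyloxy]-2-{4-[tri(propan-2-yl)silyloxy]phenyl}chroman-4-one
Product: 13 (2R,3R,4R)-7-(benzyloxy)-3-[tert-butyl(dimethyl)silyloxy]-2-{4-[tri(propan-2-yl)silyloxy]phenyl}chroman-4-ol (all-cis; 4α-OH)
Conditions: NaBH4, CeCl3·7H2O, MeOH/THF, −40 to 0 °C
Reagents that add atoms: none
Why: Luche-type hydride reduction: hydride adds to the carbonyl from the β face, anti to the axial 3-silyloxy group (Felkin–Anh, axial attack), which sets C4 as the 4α-alcohol and completes the all-cis array of the lower unit.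

Step 11
Reactants: 13 (2R,3R,4R)-7-(benzyloxy)-3-[tert-butyl(dimethyl)silyloxy]-2-{4-[tri(propan-2-yl)silyloxy]phenyl}chroman-4-ol
Product: 14 (2R,3S,4R)-7-(benzyloxy)-3,4-bis[tert-butyl(dimethyl)silyloxy]-2-{4-[tri(propan-2-yl)silyloxy]phenyl}chromane (all-cis; acceptor)
Conditions: TBSOTf, 2,6-lutidine, CH2Cl2, −40 to 0 °C
Reagents that add atoms: tert-butyldimethylsilyl triflate (TBSOTf), CC(C)(C)[Si](C)(C)OS(=O)(=O)C(F)(F)F
Why: Silylation of the benzylic 4α-hydroxyl gives a fully capped acceptor whose C4–O bond is inert to the soft promoter of the coupling and which needs no acid for its later release.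

Step 12
Reactants: 11 the 4β-benzylsulfanyl donor; 14 the all-cis bis(silyloxy) acceptor (threefold excess)
Product: 15 protected epiguibourtinidol-(4β→6)-epiguibourtinidol-4α-ol: 7-O-benzyl and 4′-O-TIPS on both units; 3-O-TBS on the upper unit; 3,4-di-O-TBS on the lower unit
Conditions: AgOSO2CF3 (1.5 equiv), 2,6-di-tert-butyl-4-methylpyridine, 4 Å MS, CH2Cl2, −40 to 0 °C
Reagents that add atoms: none
Why: Silver-promoted ionisation of the C4–S bond followed by Friedel–Crafts alkylation, the known thioether route to interflavanyl bonds: ring A of 14 attacks through C6 (para to O1, ortho to the benzyloxy group, less crowded than C8) on the β face of the cation, anti to the 2-aryl and 3-silyloxy groups, which sets the upper C4 (4β, 3,4-trans), while the excess of 14 suppresses self-alkylation of the donor.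

Step 13
Reactants: 15 the bis(benzyl ether) dimer
Product: 16 the dimer with free C7 hydroxyls on both A rings (silyl ethers kept)
Conditions: H2 (1 atm), Pd/C, EtOAc, rt
Reagents that add atoms: none
Why: Hydrogenolysis of the two aryl benzyl ethers over palladium under neutral conditions frees the two C7 phenols and should leave the silyl ethers, the pyran C–O bonds and the interflavanyl bond intact.

Step 14
Reactants: 16 the C7,C7′ bisphenol dimer
Product: 17 the bis(7-O-N,N-diethylcarbamate) dimer (lithiation precursor)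
Conditions: NaH, ClC(O)NEt2, THF, 0 to 40 °C
Reagents that add atoms: N,N-diethylcarbamoyl chloride, CCN(CC)C(Cl)=O
Why: O-acylation of the two sodium phenoxides with the carbamoyl chloride puts the strongest oxygen-based directing groups on the A rings only, the B-ring oxygens staying as bulky, non-directing silyl ethers.

Step 15
Reactants: 17 the bis(7-O-N,N-diethylcarbamate) dimer
Product: 20 the 8,8′-dihydroxy bis(7-O-carbamate) dimer (protected target), via 8,8′-dilithio species 18 (not isolated), via 8,8′-bis(dimethoxyboryl) compound 19 (not isolated)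
Conditions: s-BuLi (2.6 equiv), TMEDA, THF, −78 °C; B(OMe)3, −78 to 0 °C; AcOH, 30% H2O2, 0 °C to rt
Reagents that add atoms: sec-butyllithium, [Li]C(C)CC (lithium of 18 only); trimethyl borate, COB(OC)OC (boron and methoxy groups of 19 only); hydrogen peroxide, OO (the two C8 oxygens of 20)
Why: Directed ortho-metalation: s-BuLi/TMEDA binds to each carbamate carbonyl and removes the C8 proton, the only aryl C–H flanked by two oxygens (O1 and the C7 carbamate oxygen), to give 18; B(OMe)3 traps both C–Li bonds at −78 °C as 19 before an anionic ortho-Fries shift can start, and H2O2/AcOH moves each aryl group from boron to oxygen at the same carbon. The closest known reaction type is lithiation–borylation–oxidation of aryl O-carbamates that carry a meta alkoxy group, which metalate at the shared ortho position. No ring is closed and no stereocentre is formed; the six existing stereocentres stay untouched as long as no sp3 C–H is removed. The step needs C8 over C6 in the upper unit (two directing oxygens against one; in the lower unit C6 is already substituted), and C8 over the benzylic C2–H, the diarylmethine C4–H and the silyloxy-bearing C4–H, which are undirected and slower to deprotonate at −78 °C. The B rings are shielded by triisopropylsilyl ethers that neither direct nor acidify, and every hydroxyl is capped, so base is consumed only at the two C8 positions. The acidic peroxide work-up keeps the aryl silyl ethers and avoids carbamoyl migration to the new phenols.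

Step 16
Reactants: 20 the 8,8′-dihydroxy bis(7-O-carbamate) dimer
Product: 21 silyl-protected target with free 7,8-diols on both A rings
Conditions: LiAlH4, THF, 0 to 50 °C; aq. Rochelle salt, argon
Reagents that add atoms: none
Why: Hydride reduction of the aryl carbamates (addition to the carbonyl and loss of aryloxide, the amine part ending as N,N-diethylmethylamine) frees both C7 hydroxyls under reducing, oxygen-free conditions that protect the new catechol units.

Step 17
Reactants: 21 silyl-protected target with free 7,8-diols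
Product: 22 epioritin-(4β→6)-epioritin-4α-ol (CNP0391561.1)
Conditions: HF·pyridine, pyridine, THF, 0 °C to rt, argon
Reagents that add atoms: none
Why: Fluoride-induced cleavage of all five silyl ethers in a pyridine-buffered medium should release the target without an acid strong enough to ionise the lower C4–OH or a base that would oxidise the catechols.

**Compound list**

1 | 4-hydroxybenzaldehyde | O=Cc1ccc(O)cc1 | starting material
2 | 4-[tri(propan-2-yl)silyloxy]benzaldehyde | O=Cc1ccc(O[Si](C(C)C)(C(C)C)C(C)C)cc1 | intermediate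
3 | rac-1-{4-[tri(propan-2-yl)silyloxy]phenyl}prop-2-en-1-ol | C=CC(O)c1ccc(O[Si](C(C)C)(C(C)C)C(C)C)cc1 | intermediate
4 | (S)-[(2R)-oxiran-2-yl]{4-[tri(propan-2-yl)silyloxy]phenyl}methanol | O[C@@H](c1ccc(O[Si](C(C)C)(C(C)C)C(C)C)cc1)[C@H]1CO1 | intermediate
5 | 5-(benzyloxy)-2-bromophenol | Oc1cc(OCc2ccccc2)ccc1Br | starting material
6 | (2R)-2-[(R)-[5-(benzyloxy)-2-bromophenoxy]{4-[tri(propan-2-yl)silyloxy]phenyl}methyl]oxirane | Brc1ccc(OCc2ccccc2)cc1O[C@H](c1ccc(O[Si](C(C)C)(C(C)C)C(C)C)cc1)[C@H]1CO1 | intermediate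
7 | aryllithium from 6 (Li in place of Br) | [Li]c1ccc(OCc2ccccc2)cc1O[C@H](c1ccc(O[Si](C(C)C)(C(C)C)C(C)C)cc1)[C@H]1CO1 | intermediate (not isolated)
8 | (2R,3R)-7-(benzyloxy)-2-{4-[tri(propan-2-yl)silyloxy]phenyl}chroman-3-ol | CC(C)[Si](C(C)C)(C(C)C)Oc1ccc([C@H]2Oc3cc(OCc4ccccc4)ccc3C[C@H]2O)cc1 | intermediate
9 | (2R,3R)-7-(benzyloxy)-3-[tert-butyl(dimethyl)silyloxy]-2-{4-[tri(propan-2-yl)silyloxy]phenyl}chromane | CC(C)[Si](C(C)C)(C(C)C)Oc1ccc([C@H]2Oc3cc(OCc4ccccc4)ccc3C[C@H]2O[Si](C)(C)C(C)(C)C)cc1 | intermediate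
10 | (2R,3R,4S)-7-(benzyloxy)-3-[tert-butyl(dimethyl)silyloxy]-2-{4-[tri(propan-2-yl)silyloxy]phenyl}chroman-4-ol (4β-OH) | CC(C)[Si](C(C)C)(C(C)C)Oc1ccc([C@H]2Oc3cc(OCc4ccccc4)ccc3[C@H](O)[C@H]2O[Si](C)(C)C(C)(C)C)cc1 | intermediate
11 | (2R,3S,4S)-7-(benzyloxy)-4-(benzylsulfanyl)-3-[tert-butyl(dimethyl)silyloxy]-2-{4-[tri(propan-2-yl)silyloxy]phenyl}chromane (4β-SBn) | CC(C)[Si](C(C)C)(C(C)C)Oc1ccc([C@H]2Oc3cc(OCc4ccccc4)ccc3[C@H](SCc3ccccc3)[C@H]2O[Si](C)(C)C(C)(C)C)cc1 | intermediate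
12 | (2R,3S)-7-(benzyloxy)-3-[tert-butyl(dimethyl)silyloxy]-2-{4-[tri(propan-2-yl)silyloxy]phenyl}chroman-4-one | CC(C)[Si](C(C)C)(C(C)C)Oc1ccc([C@H]2Oc3cc(OCc4ccccc4)ccc3C(=O)[C@H]2O[Si](C)(C)C(C)(C)C)cc1 | intermediate
13 | (2R,3R,4R)-7-(benzyloxy)-3-[tert-butyl(dimethyl)silyloxy]-2-{4-[tri(propan-2-yl)silyloxy]phenyl}chroman-4-ol (4α-OH, all-cis) | CC(C)[Si](C(C)C)(C(C)C)Oc1ccc([C@H]2Oc3cc(OCc4ccccc4)ccc3[C@@H](O)[C@H]2O[Si](C)(C)C(C)(C)C)cc1 | intermediate
14 | (2R,3S,4R)-7-(benzyloxy)-3,4-bis[tert-butyl(dimethyl)silyloxy]-2-{4-[tri(propan-2-yl)silyloxy]phenyl}chromane (all-cis) | CC(C)[Si](C(C)C)(C(C)C)Oc1ccc([C@H]2Oc3cc(OCc4ccccc4)ccc3[C@@H](O[Si](C)(C)C(C)(C)C)[C@H]2O[Si](C)(C)C(C)(C)C)cc1 | intermediate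
15 | protected epiguibourtinidol-(4β→6)-epiguibourtinidol-4α-ol: 7-O-benzyl and 4′-O-TIPS on both units, 3-O-TBS (upper), 3,4-di-O-TBS (lower) | O([Si](C(C)C)(C(C)C)C(C)C)c1ccc([C@H]2Oc3c(ccc(OCc4ccccc4)c3)[C@H](c3cc4c(cc3OCc3ccccc3)O[C@H](c3ccc(O[Si](C(C)C)(C(C)C)C(C)C)cc3)[C@H](O[Si](C)(C)C(C)(C)C)[C@@H]4O[Si](C)(C)C(C)(C)C)[C@H]2O[Si](C)(C)C(C)(C)C)cc1 | intermediate
16 | the dimer of 15 with free C7 hydroxyls on both A rings | O([Si](C(C)C)(C(C)C)C(C)C)c1ccc([C@H]2Oc3c(ccc(O)c3)[C@H](c3cc4c(cc3O)O[C@H](c3ccc(O[Si](C(C)C)(C(C)C)C(C)C)cc3)[C@H](O[Si](C)(C)C(C)(C)C)[C@@H]4O[Si](C)(C)C(C)(C)C)[C@H]2O[Si](C)(C)C(C)(C)C)cc1 | intermediate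
17 | bis(7-O-N,N-diethylcarbamate) of 16 (lithiation precursor) | O([Si](C(C)C)(C(C)C)C(C)C)c1ccc([C@H]2Oc3c(ccc(OC(=O)N(CC)CC)c3)[C@H](c3cc4c(cc3OC(=O)N(CC)CC)O[C@H](c3ccc(O[Si](C(C)C)(C(C)C)C(C)C)cc3)[C@H](O[Si](C)(C)C(C)(C)C)[C@@H]4O[Si](C)(C)C(C)(C)C)[C@H]2O[Si](C)(C)C(C)(C)C)cc1 | intermediate
18 | 8,8′-dilithio derivative of 17 | O([Si](C(C)C)(C(C)C)C(C)C)c1ccc([C@H]2Oc3c(ccc(OC(=O)N(CC)CC)c3[Li])[C@H](c3cc4c(c([Li])c3OC(=O)N(CC)CC)O[C@H](c3ccc(O[Si](C(C)C)(C(C)C)C(C)C)cc3)[C@H](O[Si](C)(C)C(C)(C)C)[C@@H]4O[Si](C)(C)C(C)(C)C)[C@H]2O[Si](C)(C)C(C)(C)C)cc1 | intermediate (not isolated)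
19 | 8,8′-bis(dimethoxyboryl) derivative of 17 | O([Si](C(C)C)(C(C)C)C(C)C)c1ccc([C@H]2Oc3c(ccc(OC(=O)N(CC)CC)c3B(OC)OC)[C@H](c3cc4c(c(B(OC)OC)c3OC(=O)N(CC)CC)O[C@H](c3ccc(O[Si](C(C)C)(C(C)C)C(C)C)cc3)[C@H](O[Si](C)(C)C(C)(C)C)[C@@H]4O[Si](C)(C)C(C)(C)C)[C@H]2O[Si](C)(C)C(C)(C)C)cc1 | intermediate (not isolated)
20 | 8,8′-dihydroxy derivative of 17 (protected target with both C8 hydroxyls) | O([Si](C(C)C)(C(C)C)C(C)C)c1ccc([C@H]2Oc3c(ccc(OC(=O)N(CC)CC)c3O)[C@H](c3cc4c(c(O)c3OC(=O)N(CC)CC)O[C@H](c3ccc(O[Si](C(C)C)(C(C)C)C(C)C)cc3)[C@H](O[Si](C)(C)C(C)(C)C)[C@@H]4O[Si](C)(C)C(C)(C)C)[C@H]2O[Si](C)(C)C(C)(C)C)cc1 | intermediate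
21 | silyl-protected target: epioritin-(4β→6)-epioritin-4α-ol with 4′-O-TIPS on both units, 3-O-TBS (upper), 3,4-di-O-TBS (lower) | O([Si](C(C)C)(C(C)C)C(C)C)c1ccc([C@H]2Oc3c(ccc(O)c3O)[C@H](c3cc4c(c(O)c3O)O[C@H](c3ccc(O[Si](C(C)C)(C(C)C)C(C)C)cc3)[C@H](O[Si](C)(C)C(C)(C)C)[C@@H]4O[Si](C)(C)C(C)(C)C)[C@H]2O[Si](C)(C)C(C)(C)C)cc1 | intermediate
22 | epioritin-(4β→6)-epioritin-4α-ol (CNP0391561.1) | Oc1ccc([C@H]2Oc3c(ccc(O)c3O)[C@H](c3cc4c(c(O)c3O)O[C@H](c3ccc(O)cc3)[C@H](O)[C@@H]4O)[C@H]2O)cc1 | target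

**Step count and risks**

Total step count: 17. Longest linear sequence: 16 steps (steps 1–7 and 9–17, from 4-hydroxybenzaldehyde).

Steps most likely to fail:

1. Step 15. Process: the second metalation stalls on the crowded lower unit, or the base removes the diarylmethine C4–H or a benzylic proton, or a lithiated carbamate undergoes the anionic Fries shift before boron trapping. Fallback: the same lithiation is done once on the simple monomer, and the dimer is then assembled from 7,8-dibenzyloxy units, accepting a less nucleophilic lower unit. It sets out from 9 and comes back at 21. Hydrogenolysis of 9 (H2, Pd/C) gives the 7-phenol F1, and NaH/ClC(O)NEt2 gives the 7-O-carbamate F2. s-BuLi/TMEDA at −78 °C gives the 8-lithio carbamate F3, B(OMe)3 gives the 8-dimethoxyboryl carbamate F4, and H2O2/AcOH gives the 8-hydroxy carbamate F5. LiAlH4 gives the 7,8-diol F6, and BnBr/K2CO3 gives the 7,8-bis(benzyl ether) F7. DDQ/H2O gives the 4β-alcohol F8, which BnSH/ZnI2 converts into the 4β-benzylsulfanyl donor F9. Dess–Martin oxidation of F8 gives the ketone F10, NaBH4/CeCl3 gives the all-cis 4α-alcohol F11, and TBSOTf gives the 3,4-bis(silyl ether) acceptor F12. Coupling of F9 with F12 under the conditions of step 12 gives the tetra-O-benzyl dimer F13, whose hydrogenolysis (H2, Pd/C) gives 21.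

2. Step 12. Process: ionisation of the C4–S bond of the weakly stabilised 5-deoxy donor by the silver salt is slow, so that acid-induced loss of silyl groups and self-alkylation of the donor overtake the cross-coupling. Fallback: hard, oxophilic activation of an oxygen leaving group in place of the soft thioether. It sets out from 9 and comes back at 15. DDQ oxidation of 9 in CH2Cl2 with 2-ethoxyethanol gives the 4β-(2-ethoxyethoxy) ether F14, which with catalytic TMSOTf in CH2Cl2 at −78 °C alkylates an excess of 14 at C6 to give 15.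

3. Step 5. Process: the aryllithium attacks the internal epoxide carbon (5-exo closure to a dihydrobenzofuran) or abstracts the benzylic proton next to the ether oxygen instead of closing the six-membered ring. Fallback: electrophilic instead of anionic ring closure. It sets out from 4 and comes back at 8. Mitsunobu etherification of 4 with 3-(benzyloxy)phenol gives the bromine-free aryl ether F15, and AuCl3/AgOSO2CF3-catalysed intramolecular epoxide–arene (Friedel–Crafts) cyclisation, para to the benzyloxy group, gives 8.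

**Further compounds**

F1 | step 15 | (2R,3R)-3-[tert-butyl(dimethyl)silyloxy]-2-{4-[tri(propan-2-yl)silyloxy]phenyl}chroman-7-ol | CC(C)[Si](C(C)C)(C(C)C)Oc1ccc([C@H]2Oc3cc(O)ccc3C[C@H]2O[Si](C)(C)C(C)(C)C)cc1
F2 | step 15 | 7-O-(N,N-diethylcarbamate) of F1 | CC(C)[Si](C(C)C)(C(C)C)Oc1ccc([C@H]2Oc3cc(OC(=O)N(CC)CC)ccc3C[C@H]2O[Si](C)(C)C(C)(C)C)cc1
F3 | step 15 | 8-lithio derivative of F2 (not isolated) | CC(C)[Si](C(C)C)(C(C)C)Oc1ccc([C@H]2Oc3c([Li])c(OC(=O)N(CC)CC)ccc3C[C@H]2O[Si](C)(C)C(C)(C)C)cc1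
F4 | step 15 | 8-(dimethoxyboryl) derivative of F2 (not isolated) | CC(C)[Si](C(C)C)(C(C)C)Oc1ccc([C@H]2Oc3c(B(OC)OC)c(OC(=O)N(CC)CC)ccc3C[C@H]2O[Si](C)(C)C(C)(C)C)cc1
F5 | step 15 | 8-hydroxy derivative of F2 | CC(C)[Si](C(C)C)(C(C)C)Oc1ccc([C@H]2Oc3c(O)c(OC(=O)N(CC)CC)ccc3C[C@H]2O[Si](C)(C)C(C)(C)C)cc1
F6 | step 15 | (2R,3R)-3-[tert-butyl(dimethyl)silyloxy]-2-{4-[tri(propan-2-yl)silyloxy]phenyl}chromane-7,8-diol | CC(C)[Si](C(C)C)(C(C)C)Oc1ccc([C@H]2Oc3c(O)c(O)ccc3C[C@H]2O[Si](C)(C)C(C)(C)C)cc1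
F7 | step 15 | 7,8-bis(benzyl ether) of F6 | CC(C)[Si](C(C)C)(C(C)C)Oc1ccc([C@H]2Oc3c(OCc4ccccc4)c(OCc4ccccc4)ccc3C[C@H]2O[Si](C)(C)C(C)(C)C)cc1
F8 | step 15 | 4β-alcohol of F7 (2,3-cis-3,4-trans) | CC(C)[Si](C(C)C)(C(C)C)Oc1ccc([C@H]2Oc3c(OCc4ccccc4)c(OCc4ccccc4)ccc3[C@H](O)[C@H]2O[Si](C)(C)C(C)(C)C)cc1
F9 | step 15 | 4β-benzylsulfanyl derivative of F7 | CC(C)[Si](C(C)C)(C(C)C)Oc1ccc([C@H]2Oc3c(OCc4ccccc4)c(OCc4ccccc4)ccc3[C@H](SCc3ccccc3)[C@H]2O[Si](C)(C)C(C)(C)C)cc1
F10 | step 15 | 4-ketone of F7 (2,3-cis) | CC(C)[Si](C(C)C)(C(C)C)Oc1ccc([C@H]2Oc3c(OCc4ccccc4)c(OCc4ccccc4)ccc3C(=O)[C@H]2O[Si](C)(C)C(C)(C)C)cc1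
F11 | step 15 | all-cis 4α-alcohol of F7 | CC(C)[Si](C(C)C)(C(C)C)Oc1ccc([C@H]2Oc3c(OCc4ccccc4)c(OCc4ccccc4)ccc3[C@@H](O)[C@H]2O[Si](C)(C)C(C)(C)C)cc1
F12 | step 15 | all-cis 3,4-bis(TBS ether) of the 7,8-dibenzyloxy series | CC(C)[Si](C(C)C)(C(C)C)Oc1ccc([C@H]2Oc3c(OCc4ccccc4)c(OCc4ccccc4)ccc3[C@@H](O[Si](C)(C)C(C)(C)C)[C@H]2O[Si](C)(C)C(C)(C)C)cc1
F13 | step 15 | 7,8,7′,8′-tetra-O-benzyl (4β→6) dimer with the silyl groups of 21 | O([Si](C(C)C)(C(C)C)C(C)C)c1ccc([C@H]2Oc3c(ccc(OCc4ccccc4)c3OCc3ccccc3)[C@H](c3cc4c(c(OCc5ccccc5)c3OCc3ccccc3)O[C@H](c3ccc(O[Si](C(C)C)(C(C)C)C(C)C)cc3)[C@H](O[Si](C)(C)C(C)(C)C)[C@@H]4O[Si](C)(C)C(C)(C)C)[C@H]2O[Si](C)(C)C(C)(C)C)cc1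
F14 | step 12 | 4β-(2-ethoxyethoxy) derivative of 9 | CC(C)[Si](C(C)C)(C(C)C)Oc1ccc([C@H]2Oc3cc(OCc4ccccc4)ccc3[C@H](OCCOCC)[C@H]2O[Si](C)(C)C(C)(C)C)cc1
F15 | step 5 | (2R)-2-[(R)-[3-(benzyloxy)phenoxy]{4-[tri(propan-2-yl)silyloxy]phenyl}methyl]oxirane | c1cc(OCc2ccccc2)cc(O[C@H](c2ccc(O[Si](C(C)C)(C(C)C)C(C)C)cc2)[C@H]2CO2)c1
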